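**Plan**
- Retrosynthetic cuts, in order: the O7–prenyl ether bond; the C4a–C5 bond of ring A; the C8–C8a bond (cyclobutenone C4 to pyranone C6); the C2–C1' bond between ring C and ring B.
- Enabling feature: ring A is a pentasubstituted benzene with C5–OH para to C8–OMe, and C6–H and C7–O-alkyl between them, fused to the pyranone through C4a/C8a. A 4-methoxy-3-alkoxycyclobutenone carrying the pyranone at C4 unfolds into exactly this pattern.
- Forward order: ring C is bought as pyromeconic acid, ring B is attached by Suzuki coupling, the four-membered ring is added at pyranone C6, and ring A is formed last by thermal ring expansion.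
- Finish: cleavage of all benzyl and isopropyl ethers, peracetylation, selective release of 7-OH, Mitsunobu prenylation, deacetylation.
- Stereochemistry: the target has no stereocenter. The one stereocenter on the route, the quaternary cyclobutenone carbon, is racemic and becomes aromatic C8.

Key step: step 7

Remark: pyranone positions are numbered as in 5 (aryl at C2, benzyloxy at C3, free CH at C5 and C6); C6 of 5 is the pyran-2-yl carbon in the names of 9–13, and flavone numbering is used from 14 onwards.
Assumption: the hindered lithium amide removes the C6 hydrogen of 5 (next to the ring oxygen) rather than the C5 hydrogen, as lithium amides do at C2 of chromones.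
Remark: compounds 7, 10, 11, 12 and 14 are racemic, and their single stereocenter has no bearing on the achiral target.

**Route**

Step 1
Reactants: 1 3-hydroxy-4H-pyran-4-one (pyromeconic acid)
Product: 2 2-bromo-3-hydroxy-4H-pyran-4-one
Conditions: NBS, MeCN, 0 °C → rt, dark
Reagents that add atoms: N-bromosuccinimide, O=C1CCC(=O)N1Br
Why: Electrophilic bromination of an enol; the 3-hydroxyl makes C2 the nucleophilic carbon of the pyranone (the site where 3-hydroxy-4-pyranones also undergo hydroxyalkylation and Mannich reactions), so bromination should occur there.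

Step 2
Reactants: 2 2-bromo-3-hydroxy-4H-pyran-4-one
Product: 3 3-(benzyloxy)-2-bromo-4H-pyran-4-one
Conditions: BnBr, K2CO3, DMF, rt
Reagents that add atoms: benzyl bromide, BrCc1ccccc1
Why: Williamson ether synthesis on the acidic enolic hydroxyl; the benzyl ether later withstands the lithium amide and is removed together with the other ethers in step 8.

Step 3
Reactants: 3 3-(benzyloxy)-2-bromo-4H-pyran-4-one; 4 [4-(benzyloxy)-3-methoxyphenyl]boronic acid
Product: 5 3-(benzyloxy)-2-[4-(benzyloxy)-3-methoxyphenyl]-4H-pyran-4-one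
Conditions: PdCl2(dppf) (cat.), K3PO4, 1,4-dioxane/H2O, 80 °C
Reagents that add atoms: none
Why: Suzuki–Miyaura coupling; the C2–Br bond is a vinylogous acyl bromide that should add readily to zerovalent palladium, and the phosphate base spares the base-sensitive pyranone ring.

Step 4
Reactants: 6 diisopropyl squarate
Product: 8 3-isopropoxycyclobut-3-ene-1,2-dione (isopropyl semisquarate), via hydroxycyclobutenone 7 (not isolated)
Conditions: LiAlH(OtBu)3, THF, −78 → 0 °C; aqueous work-up; crude 7 in CH2Cl2, conc. HCl (cat.), rt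
Reagents that add atoms: none
Why: Mono-reduction of one squarate carbonyl by the hindered hydride, then acid-catalysed vinylogous ester hydrolysis with allylic transposition and loss of isopropanol, is the standard entry to alkyl semisquarates.

Step 5
Reactants: 5 3-(benzyloxy)-2-[4-(benzyloxy)-3-methoxyphenyl]-4H-pyran-4-one; 8 3-isopropoxycyclobut-3-ene-1,2-dione
Product: 11 rac-4-{5-(benzyloxy)-6-[4-(benzyloxy)-3-methoxyphenyl]-4-oxo-4H-pyran-2-yl}-4-hydroxy-3-isopropoxycyclobut-2-en-1-one, via 6-lithiopyranone 9 (not isolated), via lithium alkoxide 10 (not isolated)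
Conditions: lithium 2,2,6,6-tetramethylpiperidide (LiTMP, from the amine and n-BuLi), THF, −78 °C; then transfer onto 8, THF, −78 °C; aq. NH4Cl
Reagents that add atoms: none
Why: Lithiation of the γ-pyranone at the CH next to the ring oxygen (the counterpart of chromone C2 lithiation) gives 9, which should add 1,2 to the ketone-like carbonyl of 8 (the other carbonyl is deactivated as a vinylogous ester), placing H at the future C6 and isopropoxy at the future C7; the new quaternary center forms as a racemate and is erased in step 7.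

Step 6
Reactants: 11 rac-4-{5-(benzyloxy)-6-[4-(benzyloxy)-3-methoxyphenyl]-4-oxo-4H-pyran-2-yl}-4-hydroxy-3-isopropoxycyclobut-2-en-1-one
Product: 12 rac-4-{5-(benzyloxy)-6-[4-(benzyloxy)-3-methoxyphenyl]-4-oxo-4H-pyran-2-yl}-3-isopropoxy-4-methoxycyclobut-2-en-1-one
Conditions: MeI, Ag2O, MeCN, rt, dark
Reagents that add atoms: iodomethane, CI
Why: Purdie methylation etherifies the tertiary carbinol under near-neutral conditions that are routine for 4-hydroxycyclobutenones and should not touch the pyranone carbonyl.

Step 7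
Reactants: 12 rac-4-{5-(benzyloxy)-6-[4-(benzyloxy)-3-methoxyphenyl]-4-oxo-4H-pyran-2-yl}-3-isopropoxy-4-methoxycyclobut-2-en-1-one
Product: 15 3-(benzyloxy)-2-[4-(benzyloxy)-3-methoxyphenyl]-5-hydroxy-7-isopropoxy-8-methoxy-4H-chromen-4-one, via dienylketene 13 (not isolated), via 4aH-chromenedione 14 (not isolated)
Conditions: toluene (degassed), 110 °C, Ar
Reagents that add atoms: none
Why: Heating should open the cyclobutenone by a conrotatory 4π electrocyclic reaction in which the C4 methoxy donor rotates outward, so that the pyranonyl group lies cis to the ketene in dienylketene 13. The ketene C=C, the central enol-ether C=C and the pyranone C5=C6 bond then form a hexatriene that closes by disrotatory 6π electrocyclisation, joining the ketene carbon to pyranone C5 (the C4a–C5 bond) and closing six-membered ring A as dione 14. The 4a-hydrogen of 14 sits between two carbonyl groups, and its shift to oxygen gives the phenol, held by a hydrogen bond to the C4 carbonyl. The closest known reaction is the thermal ring expansion of 4-aryl- and 4-alkenyl-4-alkoxycyclobutenones to hydroquinone monoethers and annulated phenols (Moore rearrangement), here with a γ-pyranone double bond as the 2π partner. No stereocenter is formed, and the racemic quaternary carbon of 12 becomes aromatic C8. The step needs outward rotation of the methoxy group and closure at C5; alkoxy donors at C4 rotate outward, and C5 is the only carbon available next to the point of attachment, the other neighbour being the ring oxygen.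

Step 8
Reactants: 15 3-(benzyloxy)-2-[4-(benzyloxy)-3-methoxyphenyl]-5-hydroxy-7-isopropoxy-8-methoxy-4H-chromen-4-one
Product: 16 3,5,7-trihydroxy-2-(4-hydroxy-3-methoxyphenyl)-8-methoxy-4H-chromen-4-one (limocitrin)
Conditions: BCl3, C6HMe5, CH2Cl2, −78 → 0 °C; H2O quench
Reagents that add atoms: none
Why: Lewis acid ether cleavage; BCl3 should cleave the two benzyl ethers and the secondary isopropyl ether through stabilised carbocations while the two methyl ethers (neither peri to the carbonyl) survive, and pentamethylbenzene traps the benzyl cations before they can alkylate electron-rich C6.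

Step 9
Reactants: 16 3,5,7-trihydroxy-2-(4-hydroxy-3-methoxyphenyl)-8-methoxy-4H-chromen-4-one
Product: 17 4-(3,5,7-triacetoxy-8-methoxy-4-oxo-4H-chromen-2-yl)-2-methoxyphenyl acetate
Conditions: Ac2O, pyridine, DMAP (cat.), rt → 50 °C
Reagents that add atoms: acetic anhydride, CC(=O)OC(C)=O
Why: Exhaustive O-acetylation under nucleophilic catalysis, which should also acylate the hydrogen-bonded 5-hydroxyl.

Step 10
Reactants: 17 4-(3,5,7-triacetoxy-8-methoxy-4-oxo-4H-chromen-2-yl)-2-methoxyphenyl acetate
Product: 18 4-(3,5-diacetoxy-7-hydroxy-8-methoxy-4-oxo-4H-chromen-2-yl)-2-methoxyphenyl acetate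
Conditions: PhSH, imidazole, NMP, 0 °C → rt
Reagents that add atoms: none
Why: Chemoselective transacylation; thiolysis of aryl acetates by thiophenol/imidazole is fastest for the ester of the most acidic phenol, the 7-hydroxyl para to the C4 carbonyl, a selectivity established for peracetylated flavonols.

Step 11
Reactants: 18 4-(3,5-diacetoxy-7-hydroxy-8-methoxy-4-oxo-4H-chromen-2-yl)-2-methoxyphenyl acetate; 19 prenol (3-methylbut-2-en-1-ol)
Product: 20 4-{3,5-diacetoxy-8-methoxy-7-[(3-methylbut-2-en-1-yl)oxy]-4-oxo-4H-chromen-2-yl}-2-methoxyphenyl acetate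
Conditions: PPh3, DIAD, THF, 0 °C → rt
Reagents that add atoms: none
Why: Mitsunobu etherification of the acidic 7-phenol with the primary allylic alcohol should proceed by SN2 displacement at the unhindered CH2 under neutral conditions, so the acetates neither migrate nor cleave.

Step 12
Reactants: 20 4-{3,5-diacetoxy-8-methoxy-7-[(3-methylbut-2-en-1-yl)oxy]-4-oxo-4H-chromen-2-yl}-2-methoxyphenyl acetate
Product: 21 3,5-dihydroxy-2-(4-hydroxy-3-methoxyphenyl)-8-methoxy-7-[(3-methylbut-2-en-1-yl)oxy]-4H-chromen-4-one
Conditions: NH3 (7 M in MeOH), 0 °C → rt, Ar; concentrate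
Reagents that add atoms: none
Why: Ester aminolysis; ammonolysis of the two aryl acetates and the enol acetate should be fast at or below room temperature and leave the allylic aryl ether and the methyl ethers untouched.

**Compound list**

1 | 3-hydroxy-4H-pyran-4-one (pyromeconic acid) | O=c1ccocc1O | starting material
2 | 2-bromo-3-hydroxy-4H-pyran-4-one | O=c1ccoc(Br)c1O | intermediate
3 | 3-(benzyloxy)-2-bromo-4H-pyran-4-one | O=c1ccoc(Br)c1OCc1ccccc1 | intermediate
4 | [4-(benzyloxy)-3-methoxyphenyl]boronic acid | COc1cc(B(O)O)ccc1OCc1ccccc1 | starting material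
5 | 3-(benzyloxy)-2-[4-(benzyloxy)-3-methoxyphenyl]-4H-pyran-4-one | COc1cc(-c2occc(=O)c2OCc2ccccc2)ccc1OCc1ccccc1 | intermediate
6 | diisopropyl squarate (3,4-diisopropoxycyclobut-3-ene-1,2-dione) | CC(C)OC1=C(OC(C)C)C(=O)C1=O | starting material
7 | rac-4-hydroxy-2,3-diisopropoxycyclobut-2-en-1-one | CC(C)OC1=C(OC(C)C)C(O)C1=O | intermediate (not isolated)
8 | 3-isopropoxycyclobut-3-ene-1,2-dione (isopropyl semisquarate) | CC(C)OC1=CC(=O)C1=O | intermediate
9 | {5-(benzyloxy)-6-[4-(benzyloxy)-3-methoxyphenyl]-4-oxo-4H-pyran-2-yl}lithium | COc1cc(-c2oc([Li])cc(=O)c2OCc2ccccc2)ccc1OCc1ccccc1 | intermediate (not isolated)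
10 | lithium alkoxide of 11 (racemic) | COc1cc(-c2oc(C3(O[Li])C(=O)C=C3OC(C)C)cc(=O)c2OCc2ccccc2)ccc1OCc1ccccc1 | intermediate (not isolated)
11 | rac-4-{5-(benzyloxy)-6-[4-(benzyloxy)-3-methoxyphenyl]-4-oxo-4H-pyran-2-yl}-4-hydroxy-3-isopropoxycyclobut-2-en-1-one | COc1cc(-c2oc(C3(O)C(=O)C=C3OC(C)C)cc(=O)c2OCc2ccccc2)ccc1OCc1ccccc1 | intermediate
12 | rac-4-{5-(benzyloxy)-6-[4-(benzyloxy)-3-methoxyphenyl]-4-oxo-4H-pyran-2-yl}-3-isopropoxy-4-methoxycyclobut-2-en-1-one | COc1cc(-c2oc(C3(OC)C(=O)C=C3OC(C)C)cc(=O)c2OCc2ccccc2)ccc1OCc1ccccc1 | intermediate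
13 | (3Z)-4-{5-(benzyloxy)-6-[4-(benzyloxy)-3-methoxyphenyl]-4-oxo-4H-pyran-2-yl}-3-isopropoxy-4-methoxybuta-1,3-dien-1-one | O=C=C/C(OC(C)C)=C(\c1cc(=O)c(OCc2ccccc2)c(-c2ccc(OCc3ccccc3)c(OC)c2)o1)OC | intermediate (not isolated)
14 | rac-3-(benzyloxy)-2-[4-(benzyloxy)-3-methoxyphenyl]-7-isopropoxy-8-methoxy-4aH-chromene-4,5-dione | COc1cc(C2=C(OCc3ccccc3)C(=O)C3C(=O)C=C(OC(C)C)C(OC)=C3O2)ccc1OCc1ccccc1 | intermediate (not isolated)
15 | 3-(benzyloxy)-2-[4-(benzyloxy)-3-methoxyphenyl]-5-hydroxy-7-isopropoxy-8-methoxy-4H-chromen-4-one | COc1cc(-c2oc3c(OC)c(OC(C)C)cc(O)c3c(=O)c2OCc2ccccc2)ccc1OCc1ccccc1 | intermediate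
16 | 3,5,7-trihydroxy-2-(4-hydroxy-3-methoxyphenyl)-8-methoxy-4H-chromen-4-one (limocitrin) | COc1cc(-c2oc3c(OC)c(O)cc(O)c3c(=O)c2O)ccc1O | intermediate
17 | 4-(3,5,7-triacetoxy-8-methoxy-4-oxo-4H-chromen-2-yl)-2-methoxyphenyl acetate | COc1cc(-c2oc3c(OC)c(OC(C)=O)cc(OC(C)=O)c3c(=O)c2OC(C)=O)ccc1OC(C)=O | intermediate
18 | 4-(3,5-diacetoxy-7-hydroxy-8-methoxy-4-oxo-4H-chromen-2-yl)-2-methoxyphenyl acetate | COc1cc(-c2oc3c(OC)c(O)cc(OC(C)=O)c3c(=O)c2OC(C)=O)ccc1OC(C)=O | intermediate
19 | prenol (3-methylbut-2-en-1-ol) | CC(C)=CCO | starting material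
20 | 4-{3,5-diacetoxy-8-methoxy-7-[(3-methylbut-2-en-1-yl)oxy]-4-oxo-4H-chromen-2-yl}-2-methoxyphenyl acetate | COc1cc(-c2oc3c(OC)c(OCC=C(C)C)cc(OC(C)=O)c3c(=O)c2OC(C)=O)ccc1OC(C)=O | intermediate
21 | 3,5-dihydroxy-2-(4-hydroxy-3-methoxyphenyl)-8-methoxy-7-[(3-methylbut-2-en-1-yl)oxy]-4H-chromen-4-one (CNP0210396.0) | COc1cc(-c2oc3c(OC)c(OCC=C(C)C)cc(O)c3c(=O)c2O)ccc1O | target

**Step count and risks**

Total step count: 12. Longest linear sequence: 11 steps (steps 1–3 and 5–12, from pyromeconic acid); step 4 is a one-step side branch.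

Steps most likely to fail:

1. Step 5 (lithiation of 5 and addition to 8). The lithium amide may remove the C5 hydrogen instead, after which the ring would open by β-elimination of the ring oxygen, or the lithiated pyranone may add in conjugate fashion to unreacted 5 before it meets the semisquarate. The fallback sets out from pyranone 5 and replaces the labile lithium species by a halogen–magnesium exchange. Zincation with TMPZnCl·LiCl in THF should give the thermally robust {5-(benzyloxy)-6-[4-(benzyloxy)-3-methoxyphenyl]-4-oxo-4H-pyran-2-yl}zinc chloride F1. Iodine should convert it into 3-(benzyloxy)-2-[4-(benzyloxy)-3-methoxyphenyl]-6-iodo-4H-pyran-4-one F2, an isolable compound whose substitution site can be secured before the squarate is committed. Iodine–magnesium exchange with i-PrMgCl·LiCl at −78 °C should then give the pyranonylmagnesium chloride F3, whose addition to semisquarate 8 leads to the chloromagnesium alkoxide F4. Work-up with NH4Cl returns the route at carbinol 11.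

2. Step 7 (ring expansion). Part of the material may open with the methoxy group rotating inward, which gives a ketene that cannot close, or the ketene may be consumed by dimerisation or adventitious nucleophiles if closure onto the electron-poor C5=C6 bond is slow. The fallback sets out from carbinol 11 and moves the ring expansion ahead of the methylation, so that the free hydroxyl serves as the outward-rotating donor. Heating 11 in degassed toluene should lead through the hydroxy dienylketene F5 and the 8-hydroxy-4aH-chromene-4,5-dione F6 to 3-(benzyloxy)-2-[4-(benzyloxy)-3-methoxyphenyl]-5,8-dihydroxy-7-isopropoxy-4H-chromen-4-one F7. Methylation with MeI and K2CO3 in acetone under argon should then etherify only the 8-hydroxyl, the 5-hydroxyl being held by its hydrogen bond to the carbonyl. The route is rejoined at chromone 15.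

3. Step 10 (selective 7-O-deacetylation). Site selectivity may erode, with thiolysis of the 4'-acetate or the 3-enol acetate competing, because the 7-acetate is flanked by the 8-methoxy group. The fallback sets out from tetraacetate 17 and merges steps 10 and 11 into a base-mediated alkylation. Prenyl bromide (CC(C)=CCBr) and K2CO3 in refluxing dry acetone should cleave the most labile 7-acetate in situ and alkylate the resulting phenoxide directly. The route is rejoined at prenyl ether 20 without any new isolated compound.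

**Further compounds**

F1 | step 5 | {5-(benzyloxy)-6-[4-(benzyloxy)-3-methoxyphenyl]-4-oxo-4H-pyran-2-yl}zinc chloride | COc1cc(-c2oc([Zn]Cl)cc(=O)c2OCc2ccccc2)ccc1OCc1ccccc1
F2 | step 5 | 3-(benzyloxy)-2-[4-(benzyloxy)-3-methoxyphenyl]-6-iodo-4H-pyran-4-one | COc1cc(-c2oc(I)cc(=O)c2OCc2ccccc2)ccc1OCc1ccccc1
F3 | step 5 | {5-(benzyloxy)-6-[4-(benzyloxy)-3-methoxyphenyl]-4-oxo-4H-pyran-2-yl}magnesium chloride | COc1cc(-c2oc([Mg]Cl)cc(=O)c2OCc2ccccc2)ccc1OCc1ccccc1
F4 | step 5 | chloromagnesium alkoxide of 11 (racemic) | COc1cc(-c2oc(C3(O[Mg]Cl)C(=O)C=C3OC(C)C)cc(=O)c2OCc2ccccc2)ccc1OCc1ccccc1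
F5 | step 7 | (3Z)-4-{5-(benzyloxy)-6-[4-(benzyloxy)-3-methoxyphenyl]-4-oxo-4H-pyran-2-yl}-4-hydroxy-3-isopropoxybuta-1,3-dien-1-one | O=C=C/C(OC(C)C)=C(\c1cc(=O)c(OCc2ccccc2)c(-c2ccc(OCc3ccccc3)c(OC)c2)o1)O
F6 | step 7 | rac-3-(benzyloxy)-2-[4-(benzyloxy)-3-methoxyphenyl]-8-hydroxy-7-isopropoxy-4aH-chromene-4,5-dione | COc1cc(C2=C(OCc3ccccc3)C(=O)C3C(=O)C=C(OC(C)C)C(O)=C3O2)ccc1OCc1ccccc1
F7 | step 7 | 3-(benzyloxy)-2-[4-(benzyloxy)-3-methoxyphenyl]-5,8-dihydroxy-7-isopropoxy-4H-chromen-4-one | COc1cc(-c2oc3c(O)c(OC(C)C)cc(O)c3c(=O)c2OCc2ccccc2)ccc1OCc1ccccc1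
F0 | step 10 | none | none
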